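**Retrosynthetic overview**
- The strategy rests on ring C (C8, C9, C11, C12, C13, C14), a fully substituted 2-hydroxy-3-isopropyl-1,4-benzoquinone that shares its C8=C9 bond with the seven-membered ring B. It is built last by 4π opening and 6π closure (bond C8–C14) of a 4-hydroxycyclobutenone attached to C9, itself made from a C9 alkenyllithium and a squarate-derived isopropylcyclobutenedione.
- The C9 alkenyl iodide comes from a cyclic alkenylboronate closed by ring-closing metathesis at C8=C9. The C7 oxygen (from an aldehyde) and the C9 metal (from a methyl ketone) are therefore told apart before ring B exists.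
- Both side chains hang on the 19,10-lactone (a 6-oxabicyclo[3.2.1]octan-7-one): C10–O by iodolactonisation of a β,γ-unsaturated acid, C5–C6 by radical allylation of the resulting C5 iodide, C7 by asymmetric vinylation.
- C4 is set by copper-catalysed asymmetric conjugate methylation of a cyclohexenone ester; the regiodefined enolate is triflated for the C10–C20 coupling.
- Ring order: A (purchased) → γ-lactone → B (metathesis) → C (electrocyclic cascade); then oxidation, silyl-to-acetyl exchange at O7 and de-isopropylation at O12.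

Key step: step 15

Remark: positions are given in icetexane numbering (C19 = lactone carbonyl on C4, lactone oxygen on C10, ring B = C5, C6, C7, C8, C9, C20, C10); keto ester 1, the two allylic stannanes and diisopropyl squarate are taken as purchasable.

**Route**

Step 1
Reactants: 1 methyl 3-oxocyclohex-1-ene-1-carboxylate
Product: 3 methyl (1S)-1-methyl-3-(trifluoromethanesulfonyloxy)cyclohex-2-ene-1-carboxylate, via zinc enolate 2 (not isolated)
Conditions: Me2Zn, (CuOTf)2·C6H6 (cat.), chiral NHC–Ag complex (cat.), Et2O, −30 °C; then Tf2O, −78 → 0 °C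
Reagents that add atoms: dimethylzinc C[Zn]C; trifluoromethanesulfonic anhydride O=S(=O)(OS(=O)(=O)C(F)(F)F)C(F)(F)F
Why: Copper-catalysed asymmetric conjugate addition of a dialkylzinc to a β-ester cyclohexenone is a known way to all-carbon quaternary centres, the ligand enantiomer being chosen so that methyl is delivered to the face giving (S)-C4, and O-triflation of the regiodefined zinc enolate fixes the double bond at C5=C10.

Step 2
Reactants: 3 methyl (1S)-1-methyl-3-(trifluoromethanesulfonyloxy)cyclohex-2-ene-1-carboxylate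
Product: 4 methyl (1S)-1-methyl-3-(2-methylprop-2-en-1-yl)cyclohex-2-ene-1-carboxylate
Conditions: tributyl(2-methylallyl)stannane, Pd(PPh3)4 (cat.), LiCl, THF, 65 °C
Reagents that add atoms: tributyl(2-methylallyl)stannane CC(=C)C[Sn](CCCC)(CCCC)CCCC
Why: Stille coupling of an enol triflate with an allylic stannane in the presence of LiCl forms the C10–C20 bond and leaves the ring alkene at C5=C10, the methallyl group being indifferent to allylic transposition and no stereocentre being formed.

Step 3
Reactants: 4 methyl (1S)-1-methyl-3-(2-methylprop-2-en-1-yl)cyclohex-2-ene-1-carboxylate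
Product: 5 (1S)-1-methyl-3-(2-methylprop-2-en-1-yl)cyclohex-2-ene-1-carboxylic acid
Conditions: LiOH, THF/MeOH/H2O, 55 °C; 1 M HCl work-up
Reagents that add atoms: lithium hydroxide [Li+].[OH-]
Why: Saponification of the hindered ester should be clean because the β,γ-alkene cannot move into conjugation past the quaternary C4, which is not epimerisable.

Step 4
Reactants: 5 (1S)-1-methyl-3-(2-methylprop-2-en-1-yl)cyclohex-2-ene-1-carboxylic acid
Product: 6 (1R,5S,8R)-8-iodo-1-methyl-5-(2-methylprop-2-en-1-yl)-6-oxabicyclo[3.2.1]octan-7-one (iodine on C5 anti to the lactone bridge)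
Conditions: I2, NaHCO3, MeCN, 0 °C → rt, dark
Reagents that add atoms: iodine II
Why: Iodolactonisation of the β,γ-unsaturated acid should open the iodonium ion of the trisubstituted ring alkene at the more substituted C10 (γ-lactone, favoured under equilibrating conditions) from the face that carries the carboxyl, so that O–C10 is necessarily cis to C19 and iodine ends on C5 anti to the lactone, while the methallyl alkene has no carboxylate within reach.

Step 5
Reactants: 6 (1R,5S,8R)-8-iodo-1-methyl-5-(2-methylprop-2-en-1-yl)-6-oxabicyclo[3.2.1]octan-7-one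
Product: 7 (1S,5S,8S)-8-allyl-1-methyl-5-(2-methylprop-2-en-1-yl)-6-oxabicyclo[3.2.1]octan-7-one (allyl on C5 syn to the lactone bridge)
Conditions: allylSnBu3, AIBN (cat.), PhH, 80 °C
Reagents that add atoms: allyltributylstannane C=CC[Sn](CCCC)(CCCC)CCCC
Why: In this Keck radical allylation the C5 radical, held between two quaternary bridgeheads, should be trapped by the stannane on the face of the two-atom lactone bridge, which carries no hydrogens, and not on the face screened by the axial hydrogens of C1 and C3, which places C6 syn to the lactone and H5 anti as in the target.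

Step 6
Reactants: 7 (1S,5S,8S)-8-allyl-1-methyl-5-(2-methylprop-2-en-1-yl)-6-oxabicyclo[3.2.1]octan-7-one
Product: 8 2-[(1S,5S,8S)-1-methyl-7-oxo-5-(2-oxopropyl)-6-oxabicyclo[3.2.1]octan-8-yl]acetaldehyde
Conditions: O3, CH2Cl2/MeOH, −78 °C; Me2S work-up
Reagents that add atoms: ozone [O-][O+]=O
Why: Ozonolysis cleaves both terminal alkenes in one operation and turns the allyl group into the C7 aldehyde and the methallyl group into the C9 methyl ketone, which differentiates C7 from C9 by oxidation level without touching a stereocentre.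

Step 7
Reactants: 8 2-[(1S,5S,8S)-1-methyl-7-oxo-5-(2-oxopropyl)-6-oxabicyclo[3.2.1]octan-8-yl]acetaldehyde
Product: 9 (1S,5S,8S)-8-[(2R)-2-hydroxybut-3-en-1-yl]-1-methyl-5-(2-oxopropyl)-6-oxabicyclo[3.2.1]octan-7-one
Conditions: CH2=CHBr, CrCl2, NiCl2 (cat.), chiral sulfonamide ligand, Et3N, THF, rt
Reagents that add atoms: vinyl bromide C=CBr
Why: In the asymmetric Nozaki–Hiyama–Kishi reaction the vinylchromium species adds to the aldehyde far faster than to the methyl ketone or the lactone and is not basic enough to trigger β-elimination at C10, and the chiral ligand on chromium (enantiomer chosen for the purpose) should set (R)-C7 by reagent control.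

Step 8
Reactants: 9 (1S,5S,8S)-8-[(2R)-2-hydroxybut-3-en-1-yl]-1-methyl-5-(2-oxopropyl)-6-oxabicyclo[3.2.1]octan-7-one
Product: 10 (1S,5S,8S)-8-[(2R)-2-(tert-butyldimethylsilyloxy)but-3-en-1-yl]-1-methyl-5-(2-oxopropyl)-6-oxabicyclo[3.2.1]octan-7-one
Conditions: TBSCl, imidazole, DMF, rt
Reagents that add atoms: tert-butyldimethylsilyl chloride CC(C)(C)[Si](C)(C)Cl
Why: Silylation of the secondary allylic alcohol with TBSCl and imidazole does not enolise the methyl ketone and leaves C7 untouched.

Step 9
Reactants: 10 (1S,5S,8S)-8-[(2R)-2-(tert-butyldimethylsilyloxy)but-3-en-1-yl]-1-methyl-5-(2-oxopropyl)-6-oxabicyclo[3.2.1]octan-7-one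
Product: 12 (1S,5S,8S)-8-[(2R)-2-(tert-butyldimethylsilyloxy)but-3-en-1-yl]-1-methyl-5-[2-(trifluoromethanesulfonyloxy)prop-2-en-1-yl]-6-oxabicyclo[3.2.1]octan-7-one, via potassium enolate 11 (not isolated)
Conditions: KHMDS, THF, −78 °C; then PhNTf2
Reagents that add atoms: N-phenylbis(trifluoromethanesulfonimide) O=S(=O)(N(c1ccccc1)S(=O)(=O)C(F)(F)F)C(F)(F)F
Why: Kinetic deprotonation of a methyl ketone occurs at the methyl group and not at the neopentyl-type C20 methylene, so the terminal enolate (which cannot expel the C10 carboxylate) is O-triflated to the 2-triflyloxy-1-alkene.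

Step 10
Reactants: 12 enol triflate of step 9
Product: 13 (1S,5S,8S)-8-[(2R)-2-(tert-butyldimethylsilyloxy)but-3-en-1-yl]-1-methyl-5-[2-(4,4,5,5-tetramethyl-1,3,2-dioxaborolan-2-yl)prop-2-en-1-yl]-6-oxabicyclo[3.2.1]octan-7-one
Conditions: B2pin2, PdCl2(PPh3)2 (cat.), PPh3, KOPh, toluene, 50 °C
Reagents that add atoms: bis(pinacolato)diboron CC1(C)OB(OC1(C)C)B1OC(C)(C)C(C)(C)O1
Why: Miyaura borylation of an alkenyl triflate under phenoxide conditions exchanges OTf for Bpin at C9 and tolerates the lactone, the silyl ether and the terminal alkene.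

Step 11
Reactants: 13 alkenylboronate diene of step 10
Product: 14 C9 pinacol boronate of the 7α-(tert-butyldimethylsilyloxy) A/B lactone: ring B (C5–C6–C7–C8=C9–C20–C10) fused to the 19,10-lactone; (4S,5S,7R,10S)
Conditions: Grubbs II (cat.), toluene, 80 °C, high dilution
Reagents that add atoms: none
Why: Ring-closing metathesis of an α-substituted vinylboronate with a terminal alkene is a known route to cyclic alkenylboronates, the catalyst loading at the monosubstituted alkene and closing on the boryl alkene, with the two chains held gauche on C5 and C10 of the rigid lactone and no stereocentre formed.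

Step 12
Reactants: 14 cyclic alkenylboronate of step 11
Product: 15 C9 iodide of the 7α-(tert-butyldimethylsilyloxy) A/B lactone; (4S,5S,7R,10S)
Conditions: I2, NaOH (aq), THF, 0 °C
Reagents that add atoms: iodine II
Why: Iododeboronation of the hydroxide ate complex replaces boron by iodine at the same carbon (ipso substitution), which gives the C8=C9–I unit with the regiochemistry fixed by the metathesis.

Step 13
Reactants: 16 diisopropyl squarate; 17 isopropylmagnesium chloride
Product: 19 3-isopropoxy-4-isopropylcyclobut-3-ene-1,2-dione, via hydroxycyclobutenone adduct 18 (not isolated)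
Conditions: THF, −78 °C; then conc. HCl (cat.), CH2Cl2, rt
Reagents that add atoms: none
Why: 1,2-Addition of the Grignard reagent to one carbonyl of the squarate followed by acid-induced loss of isopropanol from the adduct is the standard route to 3-alkoxy-4-alkylcyclobutenediones and leaves no stereocentre.

Step 14
Reactants: 15 C9 iodide of the A/B lactone; 19 3-isopropoxy-4-isopropylcyclobut-3-ene-1,2-dione
Product: 21 4-hydroxy-3-isopropoxy-2-isopropylcyclobut-2-en-1-one carrying on C4 the C9 carbon of the 7α-silyloxy A/B lactone (both carbinol epimers), via alkenyllithium 20 (not isolated)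
Conditions: t-BuLi (2 equiv), Et2O, −78 °C; then 19, THF, −78 °C; aq NH4Cl
Reagents that add atoms: none
Why: Iodine–lithium exchange at −78 °C is faster than attack on the hindered neopentyl lactone, and the alkenyllithium adds 1,2 to the more electrophilic carbonyl of 19 (the one bonded to the isopropoxy-bearing carbon and not in vinylogous-ester conjugation), the new carbinol centre being uncontrolled and lost in the next step.

Step 15
Reactants: 21 4-cycloheptenyl-4-hydroxycyclobutenone of step 14
Product: 23 7α-(tert-butyldimethylsilyloxy)-12-O-isopropyl-11,14-hydroquinone of the icetexane 19,10-olide, via dienylketene 22 (not isolated)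
Conditions: toluene (degassed), 110 °C
Reagents that add atoms: none
Why: Heating cleaves the cyclobutenone bond between the carbonyl carbon (future C14) and the carbinol carbon (future C11) by thermal conrotatory 4π opening to dienylketene 22, the hydroxyl turning outward as donor groups do and the cycloheptenyl group therefore turning inward beside the ketene. Thermal disrotatory 6π electrocyclisation then joins C8 to the ketene carbon C14 and closes ring C on the C8=C9 bond of ring B, and the cyclohexa-2,4-dienone aromatises by a C8–H to O14 shift. This is the known thermal ring expansion of 4-alkenyl-4-hydroxycyclobutenones to hydroquinones. No stereocentre is formed (C8 returns to sp2) and C4, C5, C7 and C10 are not involved. The substitution pattern is fixed beforehand by the order of additions to the squarate (carbinol carbon → C11, isopropoxy carbon → C12, isopropyl carbon → C13, ketone carbon → C14). The step itself needs only the outward torquoselectivity of the hydroxyl, which holds for both carbinol epimers, and a closure faster than ketene trapping, which the s-cis geometry enforced by the ring and a nucleophile-free degassed solvent should secure.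

Step 16
Reactants: 23 hydroquinone of step 15
Product: 24 7α-(tert-butyldimethylsilyloxy)-12-O-isopropyl-6,7-dihydroicetexone (quinone)
Conditions: Ag2O, MgSO4, Et2O, rt
Reagents that add atoms: none
Why: Silver(I) oxide oxidation of a hydroquinone to the 1,4-benzoquinone is mild and neutral and removes the electron-rich arene beside the C7 silyloxy group.

Step 17
Reactants: 24 silyl ether quinone of step 16
Product: 25 7α-hydroxy-12-O-isopropyl-6,7-dihydroicetexone
Conditions: HF·pyridine, THF, 0 °C → rt
Reagents that add atoms: none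
Why: Fluoride-mediated desilylation under acidic buffering frees the C7 alcohol without C–O cleavage at C7 and avoids basic conditions that the quinone would not tolerate.

Step 18
Reactants: 25 7α-hydroxy-12-O-isopropyl-6,7-dihydroicetexone
Product: 26 7α-acetoxy-12-O-isopropyl-6,7-dihydroicetexone
Conditions: Ac2O, pyridine, DMAP (cat.), CH2Cl2, rt
Reagents that add atoms: acetic anhydride CC(=O)OC(C)=O
Why: Acylation of the secondary alcohol proceeds with retention at C7, and the C12 oxygen is still masked as its isopropyl ether so only O7 is acetylated.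

Step 19
Reactants: 26 7α-acetoxy-12-O-isopropyl-6,7-dihydroicetexone
Product: 27 7α-acetoxy-6,7-dihydroicetexone (target)
Conditions: BCl3, CH2Cl2, −78 → −20 °C; aqueous work-up
Reagents that add atoms: none
Why: Lewis-acid dealkylation of the isopropyl ether (BCl3 chelated between O12 and the C11 carbonyl of the vinylogous ester, isopropyl lost as the chloride) frees the C12 hydroxyl at low temperature while the secondary acetate and the lactone stay intact.

**Compound list**
1 | methyl 3-oxocyclohex-1-ene-1-carboxylate | COC(=O)C1=CC(=O)CCC1 | starting material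
2 | methylzinc enolate of methyl (1S)-1-methyl-3-oxocyclohexane-1-carboxylate (not isolated) | COC(=O)[C@@]1(C)CCCC(O[Zn]C)=C1 | intermediate
3 | methyl (1S)-1-methyl-3-(trifluoromethanesulfonyloxy)cyclohex-2-ene-1-carboxylate | COC(=O)[C@@]1(C)CCCC(OS(=O)(=O)C(F)(F)F)=C1 | intermediate
4 | methyl (1S)-1-methyl-3-(2-methylprop-2-en-1-yl)cyclohex-2-ene-1-carboxylate | COC(=O)[C@@]1(C)CCCC(CC(C)=C)=C1 | intermediate
5 | (1S)-1-methyl-3-(2-methylprop-2-en-1-yl)cyclohex-2-ene-1-carboxylic acid | OC(=O)[C@@]1(C)CCCC(CC(C)=C)=C1 | intermediate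
6 | (1R,5S,8R)-8-iodo-1-methyl-5-(2-methylprop-2-en-1-yl)-6-oxabicyclo[3.2.1]octan-7-one | I[C@H]1[C@]2(CCC[C@]1(C)C(=O)O2)CC(C)=C | intermediate
7 | (1S,5S,8S)-8-allyl-1-methyl-5-(2-methylprop-2-en-1-yl)-6-oxabicyclo[3.2.1]octan-7-one | C=CC[C@@H]1[C@]2(CCC[C@]1(C)C(=O)O2)CC(C)=C | intermediate
8 | 2-[(1S,5S,8S)-1-methyl-7-oxo-5-(2-oxopropyl)-6-oxabicyclo[3.2.1]octan-8-yl]acetaldehyde | O=CC[C@@H]1[C@]2(CCC[C@]1(C)C(=O)O2)CC(C)=O | intermediate
9 | (1S,5S,8S)-8-[(2R)-2-hydroxybut-3-en-1-yl]-1-methyl-5-(2-oxopropyl)-6-oxabicyclo[3.2.1]octan-7-one | C=C[C@H](O)C[C@@H]1[C@]2(CCC[C@]1(C)C(=O)O2)CC(C)=O | intermediate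
10 | (1S,5S,8S)-8-[(2R)-2-(tert-butyldimethylsilyloxy)but-3-en-1-yl]-1-methyl-5-(2-oxopropyl)-6-oxabicyclo[3.2.1]octan-7-one | CC(C)(C)[Si](C)(C)O[C@@H](C=C)C[C@@H]1[C@]2(CCC[C@]1(C)C(=O)O2)CC(C)=O | intermediate
11 | terminal potassium enolate of methyl ketone 10 (not isolated) | CC(C)(C)[Si](C)(C)O[C@@H](C=C)C[C@@H]1[C@]2(CCC[C@]1(C)C(=O)O2)CC(=C)O[K] | intermediate
12 | (1S,5S,8S)-8-[(2R)-2-(tert-butyldimethylsilyloxy)but-3-en-1-yl]-1-methyl-5-[2-(trifluoromethanesulfonyloxy)prop-2-en-1-yl]-6-oxabicyclo[3.2.1]octan-7-one | CC(C)(C)[Si](C)(C)O[C@@H](C=C)C[C@@H]1[C@]2(CCC[C@]1(C)C(=O)O2)CC(=C)OS(=O)(=O)C(F)(F)F | intermediate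
13 | (1S,5S,8S)-8-[(2R)-2-(tert-butyldimethylsilyloxy)but-3-en-1-yl]-1-methyl-5-[2-(4,4,5,5-tetramethyl-1,3,2-dioxaborolan-2-yl)prop-2-en-1-yl]-6-oxabicyclo[3.2.1]octan-7-one | CC(C)(C)[Si](C)(C)O[C@@H](C=C)C[C@@H]1[C@]2(CCC[C@]1(C)C(=O)O2)CC(=C)B3OC(C)(C)C(C)(C)O3 | intermediate
14 | C9 pinacol boronate of the 7α-(tert-butyldimethylsilyloxy) A/B lactone (cyclohept-8-ene ring B fused to the 19,10-lactone; 4S,5S,7R,10S) | CC(C)(C)[Si](C)(C)O[C@@H]1C[C@@H]2[C@]3(CCC[C@]2(C)C(=O)O3)CC(B4OC(C)(C)C(C)(C)O4)=C1 | intermediate
15 | C9 iodide of the 7α-(tert-butyldimethylsilyloxy) A/B lactone (4S,5S,7R,10S) | CC(C)(C)[Si](C)(C)O[C@@H]1C[C@@H]2[C@]3(CCC[C@]2(C)C(=O)O3)CC(I)=C1 | intermediate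
16 | diisopropyl squarate (3,4-diisopropoxycyclobut-3-ene-1,2-dione) | CC(C)OC1=C(OC(C)C)C(=O)C1=O | starting material
17 | isopropylmagnesium chloride | CC(C)[Mg]Cl | starting material
18 | 4-hydroxy-2,3-diisopropoxy-4-isopropylcyclobut-2-en-1-one (not isolated) | CC(C)OC1=C(OC(C)C)C(O)(C(C)C)C1=O | intermediate
19 | 3-isopropoxy-4-isopropylcyclobut-3-ene-1,2-dione | CC(C)OC1=C(C(C)C)C(=O)C1=O | intermediate
20 | C9 alkenyllithium of the 7α-(tert-butyldimethylsilyloxy) A/B lactone (not isolated) | CC(C)(C)[Si](C)(C)O[C@@H]1C[C@@H]2[C@]3(CCC[C@]2(C)C(=O)O3)CC([Li])=C1 | intermediate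
21 | 4-hydroxy-3-isopropoxy-2-isopropylcyclobut-2-en-1-one bearing on C4 the C9 carbon of the 7α-silyloxy A/B lactone (carbinol epimers) | CC(C)(C)[Si](C)(C)O[C@@H]1C[C@@H]2[C@]3(CCC[C@]2(C)C(=O)O3)CC(=C1)C1(O)C(OC(C)C)=C(C(C)C)C1=O | intermediate
22 | dienylketene from ring opening of 21 (not isolated) | CC(C)(C)[Si](C)(C)O[C@@H]1C[C@@H]2[C@]3(CCC[C@]2(C)C(=O)O3)CC(=C1)C(O)=C(OC(C)C)C(C(C)C)=C=O | intermediate
23 | 7α-(tert-butyldimethylsilyloxy)-12-O-isopropyl-11,14-hydroquinone of the icetexane 19,10-olide | CC(C)(C)[Si](C)(C)O[C@@H]1C[C@@H]2[C@]3(CCC[C@]2(C)C(=O)O3)Cc2c1c(O)c(C(C)C)c(OC(C)C)c2O | intermediate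
24 | 7α-(tert-butyldimethylsilyloxy)-12-O-isopropyl-6,7-dihydroicetexone | CC(C)(C)[Si](C)(C)O[C@@H]1C[C@@H]2[C@]3(CCC[C@]2(C)C(=O)O3)CC2=C1C(=O)C(C(C)C)=C(OC(C)C)C2=O | intermediate
25 | 7α-hydroxy-12-O-isopropyl-6,7-dihydroicetexone | O[C@@H]1C[C@@H]2[C@]3(CCC[C@]2(C)C(=O)O3)CC2=C1C(=O)C(C(C)C)=C(OC(C)C)C2=O | intermediate
26 | 7α-acetoxy-12-O-isopropyl-6,7-dihydroicetexone | CC(=O)O[C@@H]1C[C@@H]2[C@]3(CCC[C@]2(C)C(=O)O3)CC2=C1C(=O)C(C(C)C)=C(OC(C)C)C2=O | intermediate
27 | 7α-acetoxy-6,7-dihydroicetexone (4S,5S,7R,10S) | CC(=O)O[C@@H]1C[C@@H]2[C@]3(CCC[C@]2(C)C(=O)O3)CC2=C1C(=O)C(C(C)C)=C(O)C2=O | target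

**Step count and risks**

Total step count: 19. Longest linear sequence: 18 (steps 1–12 and 14–19); step 13 is a one-step side branch.

Steps most likely to fail:

Step 5. The C5 radical may be trapped with poor facial selectivity, or on the face of the C1–C3 bridge, which would put C6 anti to the lactone (the C5 epimer). The fallback places the C5 substituent by enolate chemistry before the lactone exists. It sets out from 1: the zinc enolate 2 from the same conjugate methylation is allylated in the flask (allyl iodide, HMPA) to methyl (1S,2S)-2-allyl-1-methyl-3-oxocyclohexane-1-carboxylate F1. C5 of F1 lies next to the C10 ketone, so it can be equilibrated with base and the epimers separated. Methallylmagnesium chloride (THF, −78 °C) should then add to the C10 ketone from the side away from the axial ester, and only the alkoxide that is cis to the ester can close the lactone, which returns the route at 7.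

Step 7. Facial selectivity of the vinyl addition to the β-branched aldehyde may be poor, giving C7 epimers. The fallback replaces vinylation by alkynylation and semireduction and sets out from 8. Zinc–ProPhenol-catalysed addition of trimethylsilylacetylene (Me2Zn, toluene), which also spares the ketone, should give (1S,5S,8S)-8-[(2R)-2-hydroxy-4-(trimethylsilyl)but-3-yn-1-yl]-1-methyl-5-(2-oxopropyl)-6-oxabicyclo[3.2.1]octan-7-one F2. Buffered desilylation (TBAF, AcOH) gives (1S,5S,8S)-8-[(2R)-2-hydroxybut-3-yn-1-yl]-1-methyl-5-(2-oxopropyl)-6-oxabicyclo[3.2.1]octan-7-one F3, and Lindlar semihydrogenation returns the route at 9.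

Step 15 (key step). Closure at C8, which sits next to the silyloxy-bearing C7, may be slow enough that the ketene is captured by its own enol hydroxyl (five-membered lactone), and the hot, electron-rich free hydroquinone may lose the benzylic C7 silyloxy group or oxidise uncontrollably. The fallback keeps the same ring opening and closure but removes the free hydroxyl; it sets out from 21. Silylation with N-trimethylsilylimidazole (non-acidic, so that the alkoxy-cyclobutenol does not ionise) gives 3-isopropoxy-2-isopropyl-4-(trimethylsilyloxy)cyclobut-2-en-1-one bearing on C4 the C9 carbon of the 7α-silyloxy A/B lactone F4. Thermolysis in toluene should give 7α-(tert-butyldimethylsilyloxy)-12-O-isopropyl-11-O-trimethylsilyl-11,14-hydroquinone of the icetexane 19,10-olide F5, and oxidative desilylation with PhI(OAc)2 in wet acetonitrile at 0 °C returns the route at quinone 24.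

Further compounds
F1 | step 5 | methyl (1S,2S)-2-allyl-1-methyl-3-oxocyclohexane-1-carboxylate | C=CC[C@@H]1C(=O)CCC[C@]1(C)C(=O)OC
F2 | step 7 | (1S,5S,8S)-8-[(2R)-2-hydroxy-4-(trimethylsilyl)but-3-yn-1-yl]-1-methyl-5-(2-oxopropyl)-6-oxabicyclo[3.2.1]octan-7-one | C[Si](C)(C)C#C[C@H](O)C[C@@H]1[C@]2(CCC[C@]1(C)C(=O)O2)CC(C)=O
F3 | step 7 | (1S,5S,8S)-8-[(2R)-2-hydroxybut-3-yn-1-yl]-1-methyl-5-(2-oxopropyl)-6-oxabicyclo[3.2.1]octan-7-one | C#C[C@H](O)C[C@@H]1[C@]2(CCC[C@]1(C)C(=O)O2)CC(C)=O
F4 | step 15 | 3-isopropoxy-2-isopropyl-4-(trimethylsilyloxy)cyclobut-2-en-1-one bearing on C4 the C9 carbon of the 7α-silyloxy A/B lactone | CC(C)(C)[Si](C)(C)O[C@@H]1C[C@@H]2[C@]3(CCC[C@]2(C)C(=O)O3)CC(=C1)C1(O[Si](C)(C)C)C(OC(C)C)=C(C(C)C)C1=O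
F5 | step 15 | 7α-(tert-butyldimethylsilyloxy)-12-O-isopropyl-11-O-trimethylsilyl-11,14-hydroquinone of the icetexane 19,10-olide | CC(C)(C)[Si](C)(C)O[C@@H]1C[C@@H]2[C@]3(CCC[C@]2(C)C(=O)O3)Cc2c1c(O)c(C(C)C)c(OC(C)C)c2O[Si](C)(C)C
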